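**Retrosynthetic overview**
1. The target comes from its 4'-O-acyl isomer, a 2-acylhydroquinone, by a 1,2 O→O shift of the (S)-2-methylbutanoyl group onto the neighbouring O-5'.
2. Key disconnection is the ring A–C(=O) bond. The CHO carbon of cinnamaldehyde acts as a nucleophilic cinnamoyl (d1) synthon, and ring A acts as an electrophilic acyloxy-dimethoxy-1,4-benzoquinone. Both carbons are natively electrophilic.
3. The acyloxyquinone comes from oxidative demethylation of 2,3,5,6-tetramethoxyphenyl (S)-2-methylbutanoate, itself made from the phenol and purchased (S)-2-methylbutanoic acid, which supplies the only stereocentre.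
4. The phenol comes from C–H hydroxylation (lithiation, borylation, oxidation) of 1,2,4,5-tetramethoxybenzene.
5. No ring is formed. Ring A and ring B are bought as benzenes; ring A passes through the quinone level and is re-aromatised in the key step.

Assumption: the target is taken exactly as the SMILES gives it, with an (E)-enone and the (S)-2-methylbutanoate on O-5'. Compounds 1, 5 (at least 98% ee) and 8 are purchased.

**Step 1**
Reactants: 1 1,2,4,5-tetramethoxybenzene
Product: 4 2,3,5,6-tetramethoxyphenol, via aryllithium 2 (not isolated), via dimethyl arylboronate 3 (not isolated)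
Conditions: n-BuLi (1.1 equiv), THF, 0 °C to rt; B(OMe)3 (1.5 equiv), −78 °C to rt; AcOH, 30% aq H2O2, 0 °C to rt
Reagents that add atoms: hydrogen peroxide, OO (the phenol oxygen of 4); n-butyllithium, [Li]CCCC (Li of 2 only); trimethyl borate, COB(OC)OC (B(OMe)2 of 3 only)
Why: Directed ortho-metalation removes a hydrogen flanked by two OMe groups (both ring hydrogens of 1 are equivalent, so only one aryllithium forms), and borylation followed by peroxide oxidation (1,2-aryl shift from boron to oxygen) converts C–Li into C–OH under mildly acidic conditions that the electron-rich phenol tolerates.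

**Step 2**
Reactants: 4 2,3,5,6-tetramethoxyphenol; 5 (S)-2-methylbutanoic acid
Product: 6 2,3,5,6-tetramethoxyphenyl (2S)-2-methylbutanoate
Conditions: DCC (1.1 equiv), DMAP (10 mol %), CH2Cl2, 0 °C to rt
Reagents that add atoms: none
Why: Steglich esterification through the O-acylisourea and the acylpyridinium ion acylates the hindered phenol under near-neutral conditions without ketene formation, so the purchased (S) stereocentre, the only one in the target, is carried over unchanged.

**Step 3**
Reactants: 6 2,3,5,6-tetramethoxyphenyl (2S)-2-methylbutanoate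
Product: 7 2,5-dimethoxy-3,6-dioxocyclohexa-1,4-dien-1-yl (2S)-2-methylbutanoate (the O-acyl derivative of 3-hydroxy-2,5-dimethoxy-1,4-benzoquinone)
Conditions: (NH4)2Ce(NO3)6 (2.5 equiv), MeCN–H2O 4:1, 0 °C, 15 min, fast extractive work-up
Reagents that add atoms: water, O (both quinone oxygens)
Why: Oxidative demethylation of a hydroquinone dimethyl ether by tetravalent cerium (two one-electron oxidations, with water attacking the ring carbons and expelling methanol) gives the para-quinone, the two possible para OMe pairs being mirror-related so that only 7 can form, while the aryl ester and its stereocentre are inert to the short, cold, acidic treatment.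

**Step 4 (key step)**
Reactants: 7 2,5-dimethoxy-3,6-dioxocyclohexa-1,4-dien-1-yl (2S)-2-methylbutanoate; 8 (E)-cinnamaldehyde
Product: 10 (E)-2',4'-dihydroxy-3',6'-dimethoxy-5'-[(2S)-2-methylbutanoyloxy]chalcone (target), via 4'-O-acyl isomer 9 (not isolated)
Conditions: 8 (5 equiv), blue LEDs (440 nm), PhCF3, N2, 20 °C; then Et3N (20 mol %), dark, N2, rt; dilute citric acid wash
Reagents that add atoms: none
Why: Proposed new method: the closest known reaction type is the photo-Friedel–Crafts acylation of quinones with aldehydes (Klinger–Kolvenbach reaction), in which triplet 7 abstracts the formyl hydrogen of 8 so that the normally electrophilic CHO carbon becomes the nucleophilic σ-cinnamoyl radical, a one-electron acyl anion equivalent that bonds to the only C–H carbon of the electrophilic quinone (the least hindered site, giving a captodatively stabilised radical next to OMe and C=O, then hydrogen return from the semiquinone and enolisation to hydroquinone 9), after which base-catalysed 1,2 O→O acyl migration through the five-membered cyclic orthoester moves the intact (S)-acyl group from O-4' (now para to the new ketone, hence the more acidic and better-leaving phenol) to the adjacent O-5', so no stereocentre is made or broken and the E alkene comes from 8.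

**Compound list**
1 | 1,2,4,5-tetramethoxybenzene | COc1cc(OC)c(OC)cc1OC | starting material
2 | 2,3,5,6-tetramethoxyphenyllithium | [Li]c1c(OC)c(OC)cc(OC)c1OC | intermediate
3 | dimethyl (2,3,5,6-tetramethoxyphenyl)boronate | COB(OC)c1c(OC)c(OC)cc(OC)c1OC | intermediate
4 | 2,3,5,6-tetramethoxyphenol | Oc1c(OC)c(OC)cc(OC)c1OC | intermediate
5 | (S)-2-methylbutanoic acid | CC[C@H](C)C(=O)O | starting material
6 | 2,3,5,6-tetramethoxyphenyl (2S)-2-methylbutanoate | CC[C@H](C)C(=O)Oc1c(OC)c(OC)cc(OC)c1OC | intermediate
7 | 2,5-dimethoxy-3,6-dioxocyclohexa-1,4-dien-1-yl (2S)-2-methylbutanoate | CC[C@H](C)C(=O)OC1=C(OC)C(=O)C=C(OC)C1=O | intermediate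
8 | (E)-cinnamaldehyde | O=C/C=C/c1ccccc1 | starting material
9 | (E)-2',5'-dihydroxy-3',6'-dimethoxy-4'-[(2S)-2-methylbutanoyloxy]chalcone | CC[C@H](C)C(=O)Oc1c(OC)c(O)c(C(=O)/C=C/c2ccccc2)c(OC)c1O | intermediate
10 | (E)-2',4'-dihydroxy-3',6'-dimethoxy-5'-[(2S)-2-methylbutanoyloxy]chalcone | CC[C@H](C)C(=O)Oc1c(O)c(OC)c(O)c(C(=O)/C=C/c2ccccc2)c1OC | target

**Total step count:** 4. **Longest linear sequence:** 4 (1 → 4 → 6 → 7 → 10).

**Three steps most likely to fail**

*Step 4.* Several things could go wrong:
- the donor-rich quinone may abstract hydrogen sluggishly;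
- its triplet may be drained by the styryl chromophore of 8, causing E/Z scrambling;
- the radical pair may couple at oxygen instead of carbon.

The fallback sets out from 7 and comes back at 10. It keeps the reversed-polarity acylation but uses acetaldehyde, the best-behaved partner for this photoreaction, and builds the enone afterwards. Irradiation of 7 with excess acetaldehyde gives 4-acetyl-3,6-dihydroxy-2,5-dimethoxyphenyl (2S)-2-methylbutanoate F1. The same catalytic Et3N treatment shifts the acyl group to give 3-acetyl-4,6-dihydroxy-2,5-dimethoxyphenyl (2S)-2-methylbutanoate F2. A BF3·OEt2-promoted Claisen–Schmidt condensation of F2 with benzaldehyde in dioxane at rt then delivers 10. These acidic conditions spare the aryl ester, which hydroxide would cleave.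

*Step 3.* Compound 7 is a vinylogous anhydride and may hydrolyse in the aqueous acidic cerium medium, or the arene may dimerise. The fallback sets out from 1 and comes back at 7, bypassing 4 and 6, and forms the C–O bond on a preformed quinone without water. Oxidation of 1 itself with (NH4)2Ce(NO3)6 gives the robust 2,5-dimethoxy-1,4-benzoquinone F3. Electrophilic bromination of its enol-ether carbon (Br2, NaOAc, AcOH) gives 3-bromo-2,5-dimethoxy-1,4-benzoquinone F4. This vinylogous acyl bromide is then treated with silver (2S)-2-methylbutanoate F5, made from 5 and Ag2O and dried, in MeCN over 4 Å sieves in the dark. Addition–elimination at the C–Br carbon, driven by precipitation of AgBr, gives 7. Attack at the OMe-bearing carbons is unproductive because the carboxylate is expelled again.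

*Step 1.* The very electron-rich phenol may be over-oxidised by H2O2, or lithiation may be incomplete. The fallback sets out from 1 and comes back at 4. It replaces metalation with electrophilic substitution followed by oxygen insertion. Rieche formylation (Cl2CHOMe, TiCl4, CH2Cl2, 0 °C) gives 2,3,5,6-tetramethoxybenzaldehyde F6. Baeyer–Villiger oxidation with mCPBA gives 2,3,5,6-tetramethoxyphenyl formate F7. Brief methanolysis (K2CO3, MeOH, N2) releases 4.

**Further compounds**
F1 | step 4 | 4-acetyl-3,6-dihydroxy-2,5-dimethoxyphenyl (2S)-2-methylbutanoate | CC[C@H](C)C(=O)Oc1c(OC)c(O)c(C(C)=O)c(OC)c1O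
F2 | step 4 | 3-acetyl-4,6-dihydroxy-2,5-dimethoxyphenyl (2S)-2-methylbutanoate | CC[C@H](C)C(=O)Oc1c(O)c(OC)c(O)c(C(C)=O)c1OC
F3 | step 3 | 2,5-dimethoxy-1,4-benzoquinone | COC1=CC(=O)C(OC)=CC1=O
F4 | step 3 | 3-bromo-2,5-dimethoxy-1,4-benzoquinone | COC1=CC(=O)C(OC)=C(Br)C1=O
F5 | step 3 | silver (2S)-2-methylbutanoate | CC[C@H](C)C(=O)[O-].[Ag+]
F6 | step 1 | 2,3,5,6-tetramethoxybenzaldehyde | COc1cc(OC)c(OC)c(C=O)c1OC
F7 | step 1 | 2,3,5,6-tetramethoxyphenyl formate | COc1cc(OC)c(OC)c(OC=O)c1OC
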